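(The runs were generated by integration from invented constants; scatter was added.)

The stirred vessel held a contest for one intermediate: substrate turned into it, two of it coupled to homo product, and one of it with partner gave target, whose crystals still count as target.

| flask | substrate | partner | temperature | remark | time |
|---|---|---|---|---|---|
| Friday's | 0.083 M | 0.108 M | 20 °C | run made earlier |  |
| Sunday's | 0.083 M | 0.054 M | 31 °C | run made earlier |  |
| Tuesday's | 0.083 M | 0.081 M | 20 °C | run made earlier |  |
| north | 0.083 M (fed, over 5.0 min) | 0.108 M | 25 °C | all else is in the flask from the start; the feed brings no volume worth counting | 12 min |
| west | 0.083 M | 0.108 M (in portions, 5, over 5.0 min) | 25 °C | first portion at the start, last at 5.0 min | 12 min |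
| south | 0.083 M (fed, over 5.0 min) | 0.108 M |  | the addition at −15 °C, then warmed to 25 °C; the feed brings no volume worth counting | 12 min |
| south-west | 0.083 M | 0.108 M | 25 °C | everything together at the start | 12 min |

- Friday's (time / min: homo product / %, target / %): 1.00: 15.7, 12.2; 2.00: 34.5, 23.8; 3.00: 43.2, 32.5; 6.00: 49.7, 42.3; 12.0: 51.3, 47.9
- Sunday's (time / min: homo product / %, target / %): 2.00: 64.0, 19.0; 4.00: 69.3, 23.6; 6.00: 71.1, 25.0; 8.00: 71.2, 26.6; 10.0: 71.2, 27.4
- Tuesday's (time / min: homo product / %, target / %): 2.00: 37.0, 19.1; 4.00: 52.1, 29.5; 6.00: 56.7, 33.7; 8.00: 57.6, 36.4; 10.0: 57.9, 38.1

(readings scatter by 0.3 percentage points)

* the flask that comes out highest in amount of homo product, in percent of the substrate charged; "all alike" if 1.5 percentage points covers them all (north / west / south / south-west / all alike)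
* amount of homo product at the end, in percent of the substrate charged, north
* amount of homo product at the end, in percent of the substrate charged, west
* amount of homo product at the end, in percent of the substrate charged, south
* amount of homo product at the end, in percent of the substrate charged, south-west

I reckoned in fractions of the substrate charge: i for intermediate, d for partner left. I took what homo product and target left of the charge as i. One late interval of each run then gave i/d times target gain over homo gain: 0.263 on Friday's, 0.194 on Tuesday's, 0.239 on Sunday's. Their mean, 0.232, is my selectivity factor s, the value of i per unit of d at which homo product and target grow equally; homo gain over target gain is i/(s·d).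

The ladder: the forecast put activation near 1.7 per minute at 25 °C. From Friday's readings, at 20 °C, a full partner charge captured intermediate at 0.284 /min, while a whole charge of intermediate coupled at 0.941 /min, faster than capture. Portions came 1.25 min apart; the feed ran 5.0 min. Homo product and target grow equally at i = 30.2% against the full partner charge of south-west, and at i = 6.03% against west's first portion.

Integrating that ratio for a whole charge of intermediate against a standing d, I got homo product 55.9% for south-west and, with d held at the first portion, 82.7% for west. West's later portions stood outside this estimate, so I committed only to more homo product in west than in south-west.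

The forecast named west, with 43% for north, 76% for west, 55% for south and 55% for south-west; for west its ground was that “partner is scarce while intermediate peaks”.

West came out highest at 73.8%, against 43.4% for north, 53.1% for south and 53.4% for south-west, so the choice stood 20 percentage points clear of the next flask. West already held 72.9% homo product at 5.00 min. In north at the end of the feed, intermediate at 26.3% and partner at 72.4% of its own charge put i/(s·d) at 1.20.

    crystals ⇌ target, rate k1*(cs1 - [target]) while solid is left; crystals form when [target] > cs1 (solubility = 1.90 mM, k = 0.570 /s)
    2 intermediate → homo product (k = 0.150 /M/s, Ea = 46.0 kJ/mol)
    substrate → intermediate (k = 0.0410 /s, Ea = 88.0 kJ/mol)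
    partner + intermediate → target (k = 0.0710 /M/s, Ea = 39.0 kJ/mol)
    (constants at 25 °C)

For the flask like west kept at 50 °C, I set the whole charge against the first portion, so s, read at lower temperatures, gave homo product 82.7%. That flask computed to 84.8%, with target 15.2%.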